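## Structural features

The target is a depsidone. Ring A carries the ester carbonyl carbon on C1, the ether oxygen on C2, a hydroxyl on C3, a methoxyl on C4, hydrogen on C5 and a methyl on C6. Ring B carries the carboxyl carbon on C1′, a hydroxyl on C2′, a methyl on C3′, the ester oxygen on C4′, the ether oxygen on C5′ and the lactol carbon on C6′. The aryl ester and the diaryl ether close a seven-membered dioxepinone (ring C), and a 3-hydroxyphthalide (ring D) is fused to C1′/C6′.

The only stereocentre is the lactol carbon of ring D, which is R. It has no stereogenic neighbour, so its configuration must come from a reagent or catalyst. It is an acylal-type carbon that opens to a formyl carboxylate under base and is therefore configurationally labile.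

The fragile groups are the aryl ester of ring C (alkoxides, hydroxide, amines at high temperature), the lactol, and the oxygen-rich ring A, which is prone to oxidation once its C3 hydroxyl is free.

The difficulty is threefold. Ring B is hexasubstituted, with two methyls and two hydroxyls that must be told apart. Both bonds of ring C end on carbons flanked by two substituents. The stereocentre must be set late and then kept away from base.

The key step uses the fact that C1 (carbonyl), C2–O, C4–O and C6–CH3 of ring A form the orsellinate pattern. Ring A with its carbonyl carbon is therefore an eight-carbon 3,5,7-triketo acid chain in disguise. Its C1 can be delivered as an acylketene to the C4′ hydroxyl, and the ring A C1–C6 bond can be closed by aldol condensation.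

## Logic of the disconnections

**22 from 21.** Three acyl–oxygen bonds are cut: one at the lactol oxygen, one at the ring A C3 oxygen and one at the ring B C2′ oxygen. In 21 the lactol oxygen is capped, so ring D cannot open and the configuration is locked. The gain is in handling, not in atoms: no earlier step has to carry a free, optically active lactol. The forward step must break acyl–oxygen bonds only and must run without base, which calls for enzyme-mediated alcoholysis.

**21 from 20.** The same O–acyl bond at the stereocentre is disconnected in the stereochemical sense, leading to racemic 20. The enantiomers of 20 interconvert through the ring-opened formyl carboxylate when an amine is present, so an enantioselective acylation can convert all the material. This removes the stereochemical problem from everything before 20. The forward step needs ring opening and closure to be faster than acylation, and the catalysed acylation to be faster than the uncatalysed one.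

**20 from 18.** The lactone C–O bond of ring D is cut and three functions are returned to masked forms: the lactol carbon as a dimethyl acetal, the carboxyl as a methyl ester, and the ring A C3 hydroxyl as a methoxymethyl ether. All three are released by aqueous acid, which the aryl ester of ring C tolerates best. The methyl ester is the one already present in 4, so no ester exchange on a di-ortho-substituted benzoate is needed and no hydrogenolysis appears in the end-game. Ring D and the stereocentre disappear. The forward step requires that acid also turns the ortho-formyl methyl ester into the hydroxy lactone, which relies on participation by the formyl hydrate.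

**18 from 17.** Ring C is opened at the ether bond between the ring A C2 oxygen and C5′, which becomes C–Br. With the ester already linking the rings, ether formation is intramolecular and seven-membered, and an intermolecular coupling of two hindered arenes is avoided. The central ring is removed and an open depside remains. The forward step is an O-arylation at a bromide flanked by two substituents, next to a base-sensitive aryl ester, and must outrun Smiles rearrangement.

**17 from 16 and 16 from 14.** First the O–CH2 bond of the methoxymethyl ether is cut, then the ring A C3–O bond. In 14, C3 is the only unsubstituted carbon ortho to a phenol, so an ortho-directed oxidation has a single site. Doing this after the C4 oxygen is methylated removes any choice between two ortho positions. The ether cap in 17 leaves exactly one oxygen that can reach the bromide. Ring A returns to the plain orsellinate pattern. The forward steps must oxidise a chelated, ester-bearing phenol without touching the ring B phenol, and cap only the non-chelated hydroxyl.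

**14 from 13.** The O–CH3 bond at ring A C4 is cut. This is the only hydroxyl of 13 not hydrogen-bonded to an ester carbonyl, so the cascade product can be used unprotected. The forward step must stop at mono-alkylation.

**13 from 3 and 10 (key step).** Two bonds are cut: the aryl ester C–O bond between the ring A carbonyl carbon and the C4′ oxygen, and the ring A C1–C6 bond. Ring A becomes the triketo acid chain stored in 3, and ring B is left as 10. The acylating species is a ketene, so a di-ortho-substituted benzoic acid never has to be activated towards a hindered phenol. Ring A, its three substituents and the ester arise in one operation from two fragments of similar size. The forward step needs the ketene to be captured by the C4′ hydroxyl (not by the C2′ hydroxyl or by its own enol oxygen), and the chain to close at carbon and not at oxygen.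

**3 from 2 and 2 from 1.** In each case the bond between an acetyl carbonyl carbon and the adjacent methylene is cut: two Claisen disconnections down to 1. The second acylation must occur at the terminal carbon of a dianion, and 3 must be used soon after it is made.

**10 back to 4.** In order: the acetal C–O bonds and O–Si bonds (10 from 8 through 9), the benzylic C=O to C–Br (8 from 7), the benzylic C–Br to C–H (7 from 6), the O–Si bonds (6 from 5) and the ring C–Br bond (5 from 4). The methyl ortho to the ester is distinguished from the methyl between the two oxygens by acidity, because only its carbanion is conjugated with the ester. A radical bromination would not guarantee that distinction. The ring bromine is placed first so that the last free ring position is blocked. The gain is a commercial benzoate that already holds both methyls, both oxygens and the carboxyl carbon in place. The forward steps need an amide base that leaves the aryl bromide and silyl ethers alone, and an oxidation mild enough not to lactonise the ortho-bromomethyl ester.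

## Other disconnections considered

**Alternative 1:** The cut removes the exocyclic acyloxy C–O bond and the lactone C–O bond of ring D, leading to the ring B dialdehyde depsidone diacetate A2. In the forward step a chiral triazolium-derived carbene adds to the formyl group next to the acetoxy-bearing carbon, and a quinone oxidant turns the adduct into an acyl azolium. An acetate source adds to the other formyl group and the resulting alkoxide is acylated, giving the (R)-acetoxyphthalide depsidone triacetate A1.
- In favour: ring D, the acyloxy group and the stereocentre would arise in one catalytic event from an achiral precursor. There is no racemic lactol and no dependence on a racemisation rate. On step economy at the stereochemical stage this is better than steps 13 and 14 of the chosen plan, and A1 stands at the same stage as 21, so the final deacylation is equal.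
- Against: A2 needs two adjacent formyl groups on a hexasubstituted ring, so the carboxyl carbon of ring B must also be brought to the aldehyde level. The choice of which formyl group is oxidised rests on a small steric and electronic difference. The carbene and the acetate are nucleophiles in the presence of the ring C aryl ester and two phenolic acetates.
- Comparison: this alternative says nothing about how rings A and C are made, so it would have to be combined with a depsidone assembly such as the one chosen here. The mechanism is catalyst-controlled face selection at an aldehyde, against catalyst-controlled selection between interconverting lactol enantiomers in the chosen plan; neither has an intrinsic advantage in control.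

**Alternative 2:** The cut removes two C–C bonds of ring B (C1′–C2′ and C5′–C6′), leading to 4-(benzyloxy)-2-[(tert-butyldimethylsilyl)oxy]-3-methylfuran A4 and tert-butyl 4,4-diethoxybut-2-ynoate A5. In the forward step a [4+2] cycloaddition joins the silyloxy carbon to the ester-bearing alkyne carbon and the unsubstituted furan carbon to the acetal-bearing carbon. Opening of the oxygen bridge then gives the ring B phenol A3.
- In favour: every substituent of ring B arrives differentiated: free hydroxyl at C5′, benzyl ether at C4′, silyl ether at C2′, the carboxyl as a tert-butyl ester and the formyl group as an acetal. No benzylic oxidation is needed and two methyls never have to be told apart. On this point it is better than steps 3 to 7 of the chosen plan, which rely on a lateral metalation and on a hydrogen bond. The regiochemistry follows from polarity matching of the donor end of A4 with the β-carbon of A5.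
- Against: A4 is not a catalogue compound and needs several steps from a tetronic acid. A3 carries oxygen, not halogen, at C5′, so the diaryl ether would have to be made with ring A as the electrophile. That does not fit a ring A that is born as a phenol in the ketene cascade. The bridge opening must go in one direction and the silyl group must not migrate.
- Comparison: the step count for ring B is likely similar to the five steps from 4, so the gain is in certainty of substitution pattern, not in length. It would pair more naturally with Alternative 3 than with the chosen key step.

**Alternative 3:** The cut removes the aryl ester C–O bond at C4′, leading to the diaryl ether carboxylic acid A7, in which C4′ carries hydrogen. In the forward step a diacetoxyiodoarene (trivalent iodine) oxidises the ring B phenol, and the ring A carboxylic acid attacks C5′, para to that phenol, to give the spiro ketal lactone A8. A boron Lewis acid then shifts the acyloxy group to C4′, and rearomatisation gives the depsidone aldehyde allyl ester A6.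
- In favour: ring B needs no halogen and ring C needs no metal-mediated coupling. The ester can only land on C4′, the sole hydrogen-bearing neighbour of the spiro carbon. The seven-membered ring comes from expansion of a six-membered spirocycle, which is kinetically easier than a direct seven-ring closure; on this point it is arguably better than step 12. The C3 oxygen of ring A is present before the rings are joined, so no late oxidation is needed; on that point it is also the equal or the better of the chosen plan.
- Against: the diaryl ether of A7 must first be made intermolecularly between two ortho,ortho′-disubstituted partners, which is harder than the intramolecular closure of step 12. The oxidant must choose the ring B phenol over the electron-rich ring A. The acyloxy shift competes with migration of carbon substituents. A6 still needs deallylation, lactol formation and the same resolution as in the chosen plan.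
- Comparison: the overall length is expected to be similar. The chosen plan builds ring A and the ester in one operation from simple fragments, whereas this alternative needs a fully substituted ring A acid made beforehand.

Key step: step 8

Assumption: the lactol carbon is taken to epimerise by ring–chain tautomerism only when a base is present, so it is released last, under neutral conditions, and is not exposed to base afterwards.

## Steps

Step 1
Reactants: 1 2,2,6-trimethyl-4H-1,3-dioxin-4-one
Product: 2 2,2-dimethyl-6-(2-oxopropyl)-4H-1,3-dioxin-4-one
Conditions: 1 (2.2 equiv), LiN(SiMe3)2 (2.2 equiv), THF, −78 °C; AcCl (1.0 equiv), −78 °C; aq. NH4Cl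
Reagents that add atoms: acetyl chloride CC(=O)Cl
Why: Vinylogous Claisen acylation: the lithium dienolate of 1 should be acylated at the exocyclic (gamma) carbon. The enolate is used in twofold excess because 2 is more acidic than 1 and consumes one equivalent.

Step 2
Reactants: 2 2,2-dimethyl-6-(2-oxopropyl)-4H-1,3-dioxin-4-one
Product: 3 6-(2,4-dioxopentyl)-2,2-dimethyl-4H-1,3-dioxin-4-one (diketo-dioxinone)
Conditions: LiN(i-Pr)2 (2.3 equiv), THF, −78 °C; MeC(O)N(OMe)Me, −78 to −40 °C; 1 M HCl to pH 3
Reagents that add atoms: N-methoxy-N-methylacetamide CC(=O)N(C)OC
Why: Second Claisen acylation through the dianion of 2: the terminal methyl carbon, deprotonated last, is the most nucleophilic site, and the chelated adduct of the Weinreb amide prevents over-addition. 3 is used promptly because it enolises and cyclises on standing.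

Step 3
Reactants: 4 methyl 2,4-dihydroxy-3,6-dimethylbenzoate (atraric acid)
Product: 5 methyl 5-bromo-2,4-dihydroxy-3,6-dimethylbenzoate
Conditions: NBS (1.0 equiv), MeCN, 0 °C
Reagents that add atoms: N-bromosuccinimide O=C1CCC(=O)N1Br
Why: Electrophilic aromatic bromination at the only unsubstituted ring carbon, which is ortho to the non-chelated hydroxyl. The halogen goes in first so that this position is blocked in all later steps.

Step 4
Reactants: 5 methyl 5-bromo-2,4-dihydroxy-3,6-dimethylbenzoate
Product: 6 methyl 5-bromo-2,4-bis[(tert-butyldimethylsilyl)oxy]-3,6-dimethylbenzoate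
Conditions: t-BuMe2SiOTf (2.5 equiv), 2,6-lutidine, CH2Cl2, 0 °C to rt
Reagents that add atoms: tert-butyldimethylsilyl triflate CC(C)(C)[Si](C)(C)OS(=O)(=O)C(F)(F)F
Why: Silylation of both phenols; the triflate is reactive enough for the chelated hydroxyl. Silyl ethers survive the amide base of step 5 and leave under non-acidic conditions that spare the acetal made in step 7.

Step 5
Reactants: 6 methyl 5-bromo-2,4-bis[(tert-butyldimethylsilyl)oxy]-3,6-dimethylbenzoate
Product: 7 methyl 3-bromo-2-(bromomethyl)-4,6-bis[(tert-butyldimethylsilyl)oxy]-5-methylbenzoate
Conditions: LiN(i-Pr)2 (1.2 equiv), THF, −78 °C; cannulation into BrCl2CCCl2Br (1.5 equiv), THF, −78 °C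
Reagents that add atoms: 1,2-dibromo-1,1,2,2-tetrachloroethane BrC(Cl)(Cl)C(Cl)(Cl)Br
Why: Lateral lithiation of an ortho-toluate: only the methyl ortho to the ester gives an ester-conjugated extended enolate, so the two ring methyls are told apart by acidity and not by radical reactivity. Inverse addition to the bromine donor should suppress Wurtz-type dimerisation.

Step 6
Reactants: 7 methyl 3-bromo-2-(bromomethyl)-4,6-bis[(tert-butyldimethylsilyl)oxy]-5-methylbenzoate
Product: 8 methyl 3-bromo-4,6-bis[(tert-butyldimethylsilyl)oxy]-2-formyl-5-methylbenzoate
Conditions: N-methylmorpholine N-oxide (4 equiv), 4 Å MS, MeCN, rt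
Reagents that add atoms: N-methylmorpholine N-oxide C[N+]1([O-])CCOCC1
Why: Amine N-oxide (Kornblum-type) oxidation: SN2 displacement of the benzylic bromide by the N-oxide oxygen and base-induced elimination should give the aldehyde at room temperature. No acid, strong base or heat is present that would lactonise the ortho-bromomethyl ester.

Step 7
Reactants: 8 methyl 3-bromo-4,6-bis[(tert-butyldimethylsilyl)oxy]-2-formyl-5-methylbenzoate
Product: 10 methyl 3-bromo-2-(dimethoxymethyl)-4,6-dihydroxy-5-methylbenzoate (ring B bromophenol), via bis-silyl acetal 9 (not isolated)
Conditions: HC(OMe)3, MeOH, TsOH·H2O (5 mol%), rt; then K2CO3 (3 equiv), rt; pH 6 phosphate work-up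
Reagents that add atoms: trimethyl orthoformate COC(OC)OC; methanol CO
Why: Orthoformate acetalisation of the hindered aldehyde under a non-nucleophilic acid, then methanolysis of the two electron-poor aryl silyl ethers once the acid is neutralised. The acetal is made first because methoxide and a free ortho-formyl ester would isomerise to the 3-methoxyphthalide.

Step 8
Reactants: 3 6-(2,4-dioxopentyl)-2,2-dimethyl-4H-1,3-dioxin-4-one; 10 methyl 3-bromo-2-(dimethoxymethyl)-4,6-dihydroxy-5-methylbenzoate
Product: 13 methyl 3-bromo-4-[(2,4-dihydroxy-6-methylbenzoyl)oxy]-2-(dimethoxymethyl)-6-hydroxy-5-methylbenzoate (bromo depside), via acylketene 11 (not isolated), via triketo aryl ester 12 (not isolated)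
Conditions: 3 (2 equiv) added over 2 h to 10 (0.3 M) in PhMe, 110 °C; cool; Cs2CO3 (2 equiv), THF, rt; AcOH to pH 5
Reagents that add atoms: none
Why: Heating 3 expels acetone by retro-[4+2] cycloreversion and gives acylketene 11, which the C4′ hydroxyl of 10 (between bromine and methyl) should capture to give aryl ester 12. The C2′ hydroxyl should stay out because it is held in a hydrogen bond to the ester carbonyl, the same bias that directs classical depside esterifications to the hydroxyl para to the ester. Slow addition of 3 to a concentrated solution of 10 keeps the phenol in large excess over the ketene, which is what lets intermolecular capture compete with capture of the ketene by its own enol oxygen. Cs2CO3 in an aprotic solvent then forms the enolate at the methylene between ester and ketone, which adds to the terminal methyl ketone in a 6-exo-trig (enolexo) aldol closure; loss of water and enolisation aromatise ring A as the 2,4-dihydroxy-6-methylbenzoate. No alcohol is present, so the activated aryl ester cannot be transesterified. The closest known reaction types are thermolysis of diketo-dioxinones with alcohols followed by base-mediated aldol aromatisation to resorcylate esters, and acetoacetylation of phenols by dioxinone-derived acylketenes. One ring (ring A) is closed and no stereocentre is formed. The selectivities needed are one phenol over the other, secured by the hydrogen bond in 10, and C-cyclisation over O-acylation to a pyranone, favoured by the carbonate base and the absence of acid.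

Step 9
Reactants: 13 methyl 3-bromo-4-[(2,4-dihydroxy-6-methylbenzoyl)oxy]-2-(dimethoxymethyl)-6-hydroxy-5-methylbenzoate
Product: 14 methyl 3-bromo-2-(dimethoxymethyl)-6-hydroxy-4-[(2-hydroxy-4-methoxy-6-methylbenzoyl)oxy]-5-methylbenzoate
Conditions: MeI (1.2 equiv), K2CO3 (1.1 equiv), acetone, rt
Reagents that add atoms: iodomethane CI
Why: Williamson methylation of the most acidic, non-chelated phenol (ring A C4). The ring A C2 hydroxyl and the ring B hydroxyl are each locked in a hydrogen bond to an ester carbonyl and should not be alkylated by one equivalent of weak base at room temperature.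

Step 10
Reactants: 14 methyl 3-bromo-2-(dimethoxymethyl)-6-hydroxy-4-[(2-hydroxy-4-methoxy-6-methylbenzoyl)oxy]-5-methylbenzoate
Product: 16 methyl 3-bromo-4-[(2,3-dihydroxy-4-methoxy-6-methylbenzoyl)oxy]-2-(dimethoxymethyl)-6-hydroxy-5-methylbenzoate, via ortho-quinone 15 (not isolated)
Conditions: IBX (1.2 equiv), DMF, rt, dark; then aq. Na2S2O4, EtOAc
Reagents that add atoms: 2-iodoxybenzoic acid (IBX) O=C1OI(=O)(O)c2ccccc12
Why: Ortho-selective phenol oxidation by the pentavalent iodine reagent: the ring A C2 phenol binds to iodine and oxygen is delivered intramolecularly to C3, the only free ortho carbon, giving ortho-quinone 15, which dithionite reduces to the catechol before work-up. The ring B phenol has no free ortho position and sits on an electron-poor ring, so it should be left alone.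

Step 11
Reactants: 16 methyl 3-bromo-4-[(2,3-dihydroxy-4-methoxy-6-methylbenzoyl)oxy]-2-(dimethoxymethyl)-6-hydroxy-5-methylbenzoate
Product: 17 methyl 3-bromo-2-(dimethoxymethyl)-6-hydroxy-4-{[2-hydroxy-4-methoxy-3-(methoxymethoxy)-6-methylbenzoyl]oxy}-5-methylbenzoate
Conditions: MOMCl (1.1 equiv), i-Pr2NEt, CH2Cl2, 0 °C
Reagents that add atoms: chloromethyl methyl ether COCCl
Why: Alkylation of the only hydroxyl not chelated to an ester carbonyl (ring A C3). This leaves the C2 hydroxyl as the single oxygen that can reach the bromide in step 12 and protects the catechol from copper-mediated oxidation.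

Step 12
Reactants: 17 methyl 3-bromo-2-(dimethoxymethyl)-6-hydroxy-4-{[2-hydroxy-4-methoxy-3-(methoxymethoxy)-6-methylbenzoyl]oxy}-5-methylbenzoate
Product: 18 methyl 6-(dimethoxymethyl)-8-hydroxy-3-methoxy-4-(methoxymethoxy)-1,9-dimethyl-11-oxo-11H-dibenzo[b,e][1,4]dioxepine-7-carboxylate (depsidone)
Conditions: CuI (0.5 equiv), N,N-dimethylglycine·HCl (1 equiv), Cs2CO3 (3 equiv), 1,4-dioxane, 90 °C, Ar, 0.01 M
Reagents that add atoms: none
Why: Intramolecular Ullmann diaryl ether synthesis: the copper phenoxide of the ring A C2 oxygen should displace the C5′ bromide and close the seven-membered ring, the ester tether holding the partners together. High dilution, the amino acid ligand and a low-polarity ether solvent are chosen to disfavour intermolecular coupling and Smiles rearrangement.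

Step 13
Reactants: 18 methyl 6-(dimethoxymethyl)-8-hydroxy-3-methoxy-4-(methoxymethoxy)-1,9-dimethyl-11-oxo-11H-dibenzo[b,e][1,4]dioxepine-7-carboxylate
Product: 20 racemic 1,4,11-trihydroxy-10-methoxy-5,8-dimethyl-1H-isobenzofuro[4,5-b][1,4]benzodioxepine-3,7-dione (racemic lactol), via formyl ester 19 (not isolated)
Conditions: 2 M HCl/THF (1:2), 45 °C
Reagents that add atoms: water O
Why: One acidic operation: hydrolysis of the methoxymethyl ether and the dimethyl acetal, then 5-exo-trig lactonisation of the formyl hydrate onto the neighbouring methyl ester with loss of methanol (the normal-ester to pseudo-acid isomerisation of ortho-formylbenzoates). The ring C aryl ester should tolerate aqueous acid at this temperature, and the lactol forms as the racemate.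

Step 14
Reactants: 20 racemic 1,4,11-trihydroxy-10-methoxy-5,8-dimethyl-1H-isobenzofuro[4,5-b][1,4]benzodioxepine-3,7-dione
Product: 21 (1R)-10-methoxy-5,8-dimethyl-3,7-dioxo-1,3-dihydro-7H-isobenzofuro[4,5-b][1,4]benzodioxepine-1,4,11-triyl tris(2-methylpropanoate)
Conditions: BTM (10 mol%; the enantiomer that gives (R)-21), (i-PrCO)2O (5 equiv), i-Pr2NEt (5 equiv), CHCl3, 0 °C, then rt
Reagents that add atoms: isobutyric anhydride CC(C)C(=O)OC(=O)C(C)C
Why: Acylative dynamic kinetic resolution of a lactol by a chiral isothiourea: the amine interconverts the lactol enantiomers through the formyl carboxylate while the acyl isothiouronium from the appropriate BTM enantiomer should acylate the (R)-lactol faster, after which the acylal can no longer ring-open. The sense of selection is to be established on the first run. The excess anhydride also esterifies both phenols at room temperature, giving one defined product with no stereochemical consequence.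

Step 15
Reactants: 21 (1R)-10-methoxy-5,8-dimethyl-3,7-dioxo-1,3-dihydro-7H-isobenzofuro[4,5-b][1,4]benzodioxepine-1,4,11-triyl tris(2-methylpropanoate)
Product: 22 (1R)-1,4,11-trihydroxy-10-methoxy-5,8-dimethyl-1H-isobenzofuro[4,5-b][1,4]benzodioxepine-3,7-dione (target)
Conditions: immobilised Burkholderia cepacia lipase, n-BuOH (10 equiv), t-BuOMe, 35 °C; filtration, evaporation, no base at any point
Reagents that add atoms: none
Why: Lipase-mediated alcoholysis in an organic solvent should cleave all three esters at the acyl–oxygen bond, so the C–O bond at the stereocentre is never broken and no base is present to open the lactol. By the empirical rule for lipases and esters of secondary carbinols, the (R)-acylal is the enantiomer the enzyme prefers, so residual (S)-ester should stay esterified and be removed on purification.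

## Compound list

1 | 2,2,6-trimethyl-4H-1,3-dioxin-4-one | CC1=CC(=O)OC(C)(C)O1 | starting material
2 | 2,2-dimethyl-6-(2-oxopropyl)-4H-1,3-dioxin-4-one | CC(=O)CC1=CC(=O)OC(C)(C)O1 | intermediate
3 | 6-(2,4-dioxopentyl)-2,2-dimethyl-4H-1,3-dioxin-4-one | CC(=O)CC(=O)CC1=CC(=O)OC(C)(C)O1 | intermediate
4 | methyl 2,4-dihydroxy-3,6-dimethylbenzoate | COC(=O)c1c(C)cc(O)c(C)c1O | starting material
5 | methyl 5-bromo-2,4-dihydroxy-3,6-dimethylbenzoate | COC(=O)c1c(C)c(Br)c(O)c(C)c1O | intermediate
6 | methyl 5-bromo-2,4-bis[(tert-butyldimethylsilyl)oxy]-3,6-dimethylbenzoate | COC(=O)c1c(C)c(Br)c(O[Si](C)(C)C(C)(C)C)c(C)c1O[Si](C)(C)C(C)(C)C | intermediate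
7 | methyl 3-bromo-2-(bromomethyl)-4,6-bis[(tert-butyldimethylsilyl)oxy]-5-methylbenzoate | COC(=O)c1c(CBr)c(Br)c(O[Si](C)(C)C(C)(C)C)c(C)c1O[Si](C)(C)C(C)(C)C | intermediate
8 | methyl 3-bromo-4,6-bis[(tert-butyldimethylsilyl)oxy]-2-formyl-5-methylbenzoate | COC(=O)c1c(C=O)c(Br)c(O[Si](C)(C)C(C)(C)C)c(C)c1O[Si](C)(C)C(C)(C)C | intermediate
9 | methyl 3-bromo-4,6-bis[(tert-butyldimethylsilyl)oxy]-2-(dimethoxymethyl)-5-methylbenzoate | COC(=O)c1c(C(OC)OC)c(Br)c(O[Si](C)(C)C(C)(C)C)c(C)c1O[Si](C)(C)C(C)(C)C | intermediate
10 | methyl 3-bromo-2-(dimethoxymethyl)-4,6-dihydroxy-5-methylbenzoate | COC(=O)c1c(C(OC)OC)c(Br)c(O)c(C)c1O | intermediate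
11 | 3,5,7-trioxooct-1-en-1-one (acylketene) | CC(=O)CC(=O)CC(=O)C=C=O | intermediate
12 | 2-bromo-3-(dimethoxymethyl)-5-hydroxy-4-(methoxycarbonyl)-6-methylphenyl 3,5,7-trioxooctanoate | CC(=O)CC(=O)CC(=O)CC(=O)Oc1c(Br)c(C(OC)OC)c(C(=O)OC)c(O)c1C | intermediate
13 | methyl 3-bromo-4-[(2,4-dihydroxy-6-methylbenzoyl)oxy]-2-(dimethoxymethyl)-6-hydroxy-5-methylbenzoate | Cc1cc(O)cc(O)c1C(=O)Oc1c(Br)c(C(OC)OC)c(C(=O)OC)c(O)c1C | intermediate
14 | methyl 3-bromo-2-(dimethoxymethyl)-6-hydroxy-4-[(2-hydroxy-4-methoxy-6-methylbenzoyl)oxy]-5-methylbenzoate | COc1cc(C)c(C(=O)Oc2c(Br)c(C(OC)OC)c(C(=O)OC)c(O)c2C)c(O)c1 | intermediate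
15 | methyl 3-bromo-2-(dimethoxymethyl)-6-hydroxy-4-{[(4-methoxy-6-methyl-2,3-dioxocyclohexa-4,6-dien-1-yl)carbonyl]oxy}-5-methylbenzoate (ortho-quinone) | COC1=CC(C)=C(C(=O)Oc2c(Br)c(C(OC)OC)c(C(=O)OC)c(O)c2C)C(=O)C1=O | intermediate
16 | methyl 3-bromo-4-[(2,3-dihydroxy-4-methoxy-6-methylbenzoyl)oxy]-2-(dimethoxymethyl)-6-hydroxy-5-methylbenzoate | COc1cc(C)c(C(=O)Oc2c(Br)c(C(OC)OC)c(C(=O)OC)c(O)c2C)c(O)c1O | intermediate
17 | methyl 3-bromo-2-(dimethoxymethyl)-6-hydroxy-4-{[2-hydroxy-4-methoxy-3-(methoxymethoxy)-6-methylbenzoyl]oxy}-5-methylbenzoate | COCOc1c(OC)cc(C)c(C(=O)Oc2c(Br)c(C(OC)OC)c(C(=O)OC)c(O)c2C)c1O | intermediate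
18 | methyl 6-(dimethoxymethyl)-8-hydroxy-3-methoxy-4-(methoxymethoxy)-1,9-dimethyl-11-oxo-11H-dibenzo[b,e][1,4]dioxepine-7-carboxylate | COc1cc(C)c2c(c1OCOC)Oc1c(c(C)c(O)c(C(=O)OC)c1C(OC)OC)OC2=O | intermediate
19 | methyl 6-formyl-4,8-dihydroxy-3-methoxy-1,9-dimethyl-11-oxo-11H-dibenzo[b,e][1,4]dioxepine-7-carboxylate | COc1cc(C)c2c(c1O)Oc1c(c(C)c(O)c(C(=O)OC)c1C=O)OC2=O | intermediate
20 | racemic 1,4,11-trihydroxy-10-methoxy-5,8-dimethyl-1H-isobenzofuro[4,5-b][1,4]benzodioxepine-3,7-dione | COc1cc(C)c2c(c1O)Oc1c(c(C)c(O)c3c1C(O)OC3=O)OC2=O | intermediate
21 | (1R)-10-methoxy-5,8-dimethyl-3,7-dioxo-1,3-dihydro-7H-isobenzofuro[4,5-b][1,4]benzodioxepine-1,4,11-triyl tris(2-methylpropanoate) | COc1cc(C)c2c(c1OC(=O)C(C)C)Oc1c(c(C)c(OC(=O)C(C)C)c3c1[C@H](OC(=O)C(C)C)OC3=O)OC2=O | intermediate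
22 | (1R)-1,4,11-trihydroxy-10-methoxy-5,8-dimethyl-1H-isobenzofuro[4,5-b][1,4]benzodioxepine-3,7-dione | COc1cc(C)c2c(c1O)Oc1c(c(C)c(O)c3c1[C@H](O)OC3=O)OC2=O | target

## Step count and least certain steps

Total: 15 steps (2 to 3, 5 to 10, 8 from the key step to the target). Longest linear sequence: 13 steps (4 to 22, steps 3 to 15).

**Step 8 (key step).** The most likely failure is capture of the acylketene by its own enol oxygen, or O-acylative cyclisation of the triketo aryl ester with expulsion of the phenoxide, both leading to a pyranone. This can happen because the phenol is hindered, weakly nucleophilic and a good leaving group. Fallback: classical depside esterification. Setting out from 10, commercial 2-hydroxy-4-methoxy-6-methylbenzoic acid F1 would be coupled to the C4′ hydroxyl with dicyclohexylcarbodiimide in toluene/ether at room temperature. The chelated hydroxyls of both partners stay out, and the route is rejoined at 14, with steps 8 and 9 bypassed.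

**Step 10.** Ligand exchange and oxygen transfer may be too slow on a chelated phenol that carries an ester, so that the substrate is returned or the ring B phenol is dearomatised at its methyl-bearing ortho carbon instead. Fallback: setting out from 14, magnesium-mediated ortho-formylation (MgCl2, Et3N, paraformaldehyde, MeCN, 70 °C) at the only free ortho position would give the salicylaldehyde F2. Dakin oxidation (H2O2, catalytic diphenyl diselenide, CH2Cl2) would give the aryl formate F3, and brief methanolysis (KHCO3, MeOH, 0 °C) would rejoin the route at 16.

**Step 12.** Oxidative addition at a bromide flanked by two substituents and para to a phenoxide may be slow enough for base-induced Smiles rearrangement or cleavage of the aryl ester to compete. Fallback: setting out from 17, Miyaura borylation (Pd(OAc)2, SPhos, bis(pinacolato)diboron, KOAc, dioxane, 80 °C) would give the pinacol boronate F4. Oxidative Chan–Lam etherification (Cu(OAc)2, pyridine, 4 Å MS, CH2Cl2, air, rt) proceeds at room temperature with a weak base and would rejoin the route at 18.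

**Step 13.** Lactonisation may stall after acetal hydrolysis because the methyl ester is di-ortho-substituted, and forcing the acid may then start to hydrolyse ring C. Fallback: setting out from 18, the ester methyl would be removed by SN2 dealkylation (LiI, EtOAc, reflux) to give the carboxylic acid F5. Mild aqueous acid (1 M HCl/THF, rt) would then unmask the acetal and the methoxymethyl ether, and the free acid closes to the lactol, rejoining the route at 20.

**Step 14.** Enantioselectivity may be eroded by uncatalysed acylation of the lactol or of the ring-opened carboxylate by the anhydride, or by slow interconversion of the crowded lactol enantiomers. Fallback: setting out from 20, non-selective peracylation ((i-PrCO)2O, DMAP, Et3N, CH2Cl2) would give the racemic triester F6. Because the acylal is configurationally stable, preparative chromatography on a chiral stationary phase would separate 21 from its (S)-enantiomer F7, and the route is rejoined at 21.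

**Step 15.** Alcoholysis of the two hindered aryl isobutyrates may be incomplete, or the enzyme may accept the bulky substrate only slowly; the freed lactol could also epimerise on the enzyme support. Fallback: setting out from 20, the racemic lactol would be resolved directly by preparative chromatography on a chiral stationary phase with an acidified eluent, which delivers 22 with no acyl group to remove. The unwanted (S)-lactol F8 would be racemised with a catalytic amine and returned to 20.

## Further compounds

F1 | step 8 | 2-hydroxy-4-methoxy-6-methylbenzoic acid | COc1cc(C)c(C(=O)O)c(O)c1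
F2 | step 10 | methyl 3-bromo-2-(dimethoxymethyl)-4-[(3-formyl-2-hydroxy-4-methoxy-6-methylbenzoyl)oxy]-6-hydroxy-5-methylbenzoate | COc1cc(C)c(C(=O)Oc2c(Br)c(C(OC)OC)c(C(=O)OC)c(O)c2C)c(O)c1C=O
F3 | step 10 | methyl 3-bromo-2-(dimethoxymethyl)-4-{[3-(formyloxy)-2-hydroxy-4-methoxy-6-methylbenzoyl]oxy}-6-hydroxy-5-methylbenzoate | COc1cc(C)c(C(=O)Oc2c(Br)c(C(OC)OC)c(C(=O)OC)c(O)c2C)c(O)c1OC=O
F4 | step 12 | methyl 2-(dimethoxymethyl)-6-hydroxy-4-{[2-hydroxy-4-methoxy-3-(methoxymethoxy)-6-methylbenzoyl]oxy}-5-methyl-3-(4,4,5,5-tetramethyl-1,3,2-dioxaborolan-2-yl)benzoate | COCOc1c(OC)cc(C)c(C(=O)Oc2c(B3OC(C)(C)C(C)(C)O3)c(C(OC)OC)c(C(=O)OC)c(O)c2C)c1O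
F5 | step 13 | 6-(dimethoxymethyl)-8-hydroxy-3-methoxy-4-(methoxymethoxy)-1,9-dimethyl-11-oxo-11H-dibenzo[b,e][1,4]dioxepine-7-carboxylic acid | COc1cc(C)c2c(c1OCOC)Oc1c(c(C)c(O)c(C(=O)O)c1C(OC)OC)OC2=O
F6 | step 14 | racemic 10-methoxy-5,8-dimethyl-3,7-dioxo-1,3-dihydro-7H-isobenzofuro[4,5-b][1,4]benzodioxepine-1,4,11-triyl tris(2-methylpropanoate) | COc1cc(C)c2c(c1OC(=O)C(C)C)Oc1c(c(C)c(OC(=O)C(C)C)c3c1C(OC(=O)C(C)C)OC3=O)OC2=O
F7 | step 14 | (1S)-10-methoxy-5,8-dimethyl-3,7-dioxo-1,3-dihydro-7H-isobenzofuro[4,5-b][1,4]benzodioxepine-1,4,11-triyl tris(2-methylpropanoate) | COc1cc(C)c2c(c1OC(=O)C(C)C)Oc1c(c(C)c(OC(=O)C(C)C)c3c1[C@@H](OC(=O)C(C)C)OC3=O)OC2=O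
F8 | step 15 | (1S)-1,4,11-trihydroxy-10-methoxy-5,8-dimethyl-1H-isobenzofuro[4,5-b][1,4]benzodioxepine-3,7-dione | COc1cc(C)c2c(c1O)Oc1c(c(C)c(O)c3c1[C@@H](O)OC3=O)OC2=O
A1 | alternative 1 | (R)-acetoxyphthalide depsidone triacetate | COc1cc(C)c2c(c1OC(C)=O)Oc1c(c(C)c(OC(C)=O)c3c1[C@H](OC(C)=O)OC3=O)OC2=O
A2 | alternative 1 | ring B dialdehyde depsidone diacetate | COc1cc(C)c2c(c1OC(C)=O)Oc1c(c(C)c(OC(C)=O)c(C=O)c1C=O)OC2=O
A3 | alternative 2 | tert-butyl 4-(benzyloxy)-6-[(tert-butyldimethylsilyl)oxy]-2-(diethoxymethyl)-3-hydroxy-5-methylbenzoate | CCOC(OCC)c1c(O)c(OCc2ccccc2)c(C)c(O[Si](C)(C)C(C)(C)C)c1C(=O)OC(C)(C)C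
A4 | alternative 2 | 4-(benzyloxy)-2-[(tert-butyldimethylsilyl)oxy]-3-methylfuran | Cc1c(O[Si](C)(C)C(C)(C)C)occ1OCc1ccccc1
A5 | alternative 2 | tert-butyl 4,4-diethoxybut-2-ynoate | CCOC(OCC)C#CC(=O)OC(C)(C)C
A6 | alternative 3 | depsidone aldehyde allyl ester | COc1cc(C)c2c(c1OCC=C)Oc1c(c(C)c(O)c(C(=O)OCC=C)c1C=O)OC2=O
A7 | alternative 3 | diaryl ether carboxylic acid | COc1cc(C)c(C(=O)O)c(Oc2cc(C)c(O)c(C(=O)OCC=C)c2C=O)c1OCC=C
A8 | alternative 3 | spiro ketal lactone | COc1cc(C)c2c(c1OCC=C)OC1(C=C(C)C(=O)C(C(=O)OCC=C)=C1C=O)OC2=O
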